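I decided to stop asking how far these flasks go and to ask how they split.

all flasks: starting material 34 mM; reagent 20.4 mM
- Sunday's: second substrate 34 mM; free catalyst 0.12 mM; run made earlier
- Tuesday's: second substrate 34 mM; free catalyst 0.22 mM; run made earlier
- beta: second substrate 34.0 mM; free catalyst 0.16 mM; time 20 d
- delta: second substrate 34.0 mM; free catalyst 0.32 mM; time 20 d

| run | time / d | uncatalysed product / % | starting material / % | target / % |
|---|---|---|---|---|
| Sunday's | 3.00 | 8.4 | 65.9 | 24.1 |
| Sunday's | 6.00 | 8.8 | 66.1 | 24.9 |
| Sunday's | 10.0 | 9.3 | 66.5 | 23.8 |
| Sunday's | 12.0 | 9.1 | 67.4 | 24.6 |
| Sunday's | 15.0 | 8.9 | 66.2 | 24.5 |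
| Sunday's | 20.0 | 8.6 | 67.0 | 25.6 |
| Tuesday's | 3.00 | 6.8 | 65.0 | 27.8 |
| Tuesday's | 6.00 | 5.0 | 64.8 | 28.6 |
| Tuesday's | 10.0 | 5.1 | 65.4 | 27.4 |
| Tuesday's | 12.0 | 6.2 | 65.1 | 27.8 |
| Tuesday's | 15.0 | 5.9 | 64.9 | 28.7 |
| Tuesday's | 20.0 | 6.5 | 64.9 | 29.0 |

(scatter of a reading: 0.5 percentage points)

* which of these there is most of at the end, counted by the starting material in it, beta (uncatalysed product / target / starting material)
* which of these there is most of at the end, counted by the starting material in it, delta (uncatalysed product / target / starting material)
* the largest of these amounts at the end, in percent of the starting material charged, beta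
* the largest of these amounts at the end, in percent of the starting material charged, delta



**The runs.** Neither run moved much after its first reading at 3.00 d, so I took the readings as end states. Tuesday's run had more free catalyst than Sunday's and ended with less uncatalysed product. Starting material stayed the largest amount in both, at 67.0 % and 64.9 %.

**The ratio.** Target comes by a path that needs free catalyst. Uncatalysed product comes by one that does not. I assumed both rates carry the same starting material and reagent. Divide one rate by the other, and those concentrations drop out. Time drops out too if free catalyst holds at its charge, and I assumed that. Target over uncatalysed product should then equal a constant times free catalyst.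

**The reckoning.** Summed over its readings, Sunday's run gave a ratio of 2.78, and Tuesday's gave 4.77. Per free catalyst charged, that is 23.1 /mM and 21.7 /mM. Their mean, 22.4 /mM, is my steering number: a selectivity factor per unit of catalyst. It gave a ratio of 3.59 for beta and 7.17 for delta. I reckoned the split, not the amounts.

**The forecast.** The forecast named starting material for beta and starting material for delta, with 65.8 % and 64.3 %. It read the runs as “catalyst steering the split, not the extent of reaction”. Its ratios, 3.5 and 7, lay close to mine.

**The result.** Starting material was the largest amount in both flasks, at 65.7 % in beta and 64.4 % in delta. Reagent, the limiting reagent, stood at 0 % in beta and 0 % in delta.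

    starting material + reagent → uncatalysed product (k = 1.13 /M/h)
    starting material + reagent + free catalyst → free catalyst + target (k = 27200 /M²/h)
    second substrate + reagent + free catalyst → free catalyst + second product (k = 14700 /M²/h)
    2 reagent → homo dimer (k = 2.23 /M/h)
    2 free catalyst → spent catalyst (k = 90.8 /M/h)

**The split.** In delta at 0.0588 d, the catalysed path used starting material 7.1 times as fast as the uncatalysed path, or 22.2 /mM per free catalyst charged, against my 22.4 /mM. The end ratios were 3.42 in beta and 6.72 in delta, a little under my 3.59 and 7.17. A neighbour flask was delta with 140 mM of second substrate. It ended with 81.3 % of starting material, and its ratio was 7.24.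

The runs come from a simulation with constants of no real substance, noise included.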